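The easy step is the tail of the alpha run: between 3.00 min and 4.00 min Q falls from 45.9% to 33.5%, which reads as a first-order loss of 0.315 min⁻¹. Counting what is left rather than what is made, the reckoning then needs one further given: how long a flask's D has been in. Maple's portions arrive on average 0.750 min after the start, and birch's whole charge arrives at the start. Reckoned as if Q formed the moment its D arrives, the part of the Q formed that is still Q at the end comes to 0.359 for maple; this is the kept fraction, a survival fraction. For birch it is 0.284, so the reckoning keeps more in maple than in birch, by a factor of 1.26.

| flask | D | E | remark | time |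
|---|---|---|---|---|
| delta | 0.050 M (in portions, 4) | 0.0059 M | run made earlier; portions every 30 s |  |
| alpha | 0.050 M (in portions, 4) | 0.0067 M | run made earlier; portions every 30 s |  |
| eta | 0.050 M (in portions, 4) | 0.0087 M | run made earlier; portions every 30 s |  |
| birch | 0.050 M | 0.00500 M | everything together at the start | 4.0 min |
| maple | 0.050 M (in portions, 4) | 0.0100 M | the portions of D follow each other after 30 s, the first at the start | 4.0 min |

| delta: time / min | delta: Q / % | alpha: time / min | alpha: Q / % | eta: time / min | eta: Q / % |
|---|---|---|---|---|---|
| 0.333 | 9.4 | 0.333 | 10.0 | 0.333 | 9.5 |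
| 0.667 | 18.8 | 1.00 | 25.7 | 0.667 | 17.9 |
| 1.00 | 25.6 | 2.00 | 50.0 | 1.00 | 24.1 |
| 2.00 | 50.9 | 3.00 | 45.9 | 2.00 | 49.5 |
| 4.00 | 33.7 | 4.00 | 33.5 | 4.00 | 32.2 |

(standard deviation of a reading: 0.5 percentage points)

- the earlier runs were read with a standard deviation of 0.5 percentage points
- a reading or a percentage of Q counts all its forms, free or not

- which one finishes higher in amount of Q, in percent of the D charged ("neither" within 2 percentage points) (birch / maple / neither)
- amount of Q at the end, in percent of the D charged, birch
- amount of Q at the end, in percent of the D charged, maple

The eta run, nearest in E, ends at 32.2%, so maple should end near that and birch near 25.4%. Is one number enough? E stands outside it, and the end readings from delta to eta move by 1.5 percentage points. The share of D reaching Q also stands outside it, and no earlier run shows a single charge, so the birch figure assumes an equal share.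

The forecast gives maple, with birch at 27.5% and maple at 31.5%, on the ground that “The peak also comes earlier, so decay runs longer”. Its birch figure is higher than the reckoning above.

The flask gives maple: birch 22.6%, maple 31.3%.

    D → Q (k = 0.0280 s⁻¹)
    2 D → G (k = 0.170 M⁻¹ s⁻¹)
    Q → L (k = 0.00600 s⁻¹)
    D + E → J (k = 0.680 M⁻¹ s⁻¹)
    X ⇌ Q, rate k5*(cs5 - [Q]) while solid is left; crystals form when [Q] > cs5 (solubility = 21.0 mM, k = 0.0760 s⁻¹)

At 2.00 min birch held 1.81% of D and maple 13.0%, and by 4.00 min Q had passed into L until Q over Q plus L stood at 0.401 in maple, beside a kept fraction of 0.359, and at 0.307 in birch, beside 0.284. A neighbour of maple, dosed alike and so with the same kept fraction of 0.359, held 0.025 M of E and ended with 24.5% of Q and 40.8% of L, a ratio of 0.375.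

All runs are calculated for substances that don't exist.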